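**Retrosynthetic overview**
1. The 4-hydroxybenzoate is cut last. The secondary allylic C5–OH of a (1E,3Z)-cyclodeca-1,3-diene-5,7-diol is acylated beside the unreactive tertiary C7–OH.
2. The plan rests on C1 and C2, the two carbons of the trisubstituted E alkene of the ten-membered carbocycle. C1 (methyl-bearing) is read as a methyl ketone and C2, conjugated with C3=C4, as a Z-enal carbon, so the only ring closes by reductive carbonyl–carbonyl (McMurry) coupling of an open-chain 1,10-keto-enal.
3. The ketone unit (C10, C1, C1-methyl) enters late, by acetonyl Wittig olefination of a C9 aldehyde and 1,4-reduction. It therefore never meets carbanions or free C5/C7 hydroxyls (which would trap it as a 2,9-dioxabicyclo[3.3.1]nonane ketal) and needs no protecting group.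
4. The 3Z alkene comes from syn-carbocupration of a C2–C5 ynoate with an isopropyl cuprate. C5 (S) is set by reagent-controlled reduction of the ynone, because C7 with its look-alike methyl and methylene arms is a weak 1,3-director.
5. C5–C9 and the C7 carbinol come from (R)-mevalonolactone, opened to a Weinreb amide that masks C9. One ring is formed, in the key step.

Key step: step 13

Remark: the ring numbering of the target is used for all open-chain compounds (C1 methyl-bearing alkene carbon, C4 isopropyl-bearing, C5 acyloxy carbon, C7 tertiary carbinol, C8–C10 methylenes). The target is (1E,3Z,5S,7S); the C7 descriptor reads R up to compound 16 only because C8 outranks C6 there, while the spatial arrangement never changes.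

**Step 1**
Reactants: 1 (R)-mevalonolactone
Product: 2 (3R)-3,5-dihydroxy-N-methoxy-N,3-dimethylpentanamide
Conditions: MeNH(OMe)·HCl, AlMe3, CH2Cl2, 0 °C to rt; aq. potassium sodium tartrate; crude product used at once
Reagents that add atoms: N,O-dimethylhydroxylamine hydrochloride, CNOC.Cl
Why: Weinreb aminolysis of a δ-lactone with the aluminium amide breaks only the acyl–oxygen bond, so the C7 carbinol of 1 is carried over unchanged, C9 is masked at the acid level and C5 is freed as the primary alcohol.

**Step 2**
Reactants: 2 (3R)-3,5-dihydroxy-N-methoxy-N,3-dimethylpentanamide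
Product: 3 (3R)-N-methoxy-N,3-dimethyl-3,5-bis(triethylsilyloxy)pentanamide
Conditions: TESOTf (2.5 equiv), 2,6-lutidine, CH2Cl2, −78 to 0 °C
Reagents that add atoms: triethylsilyl triflate, CC[Si](CC)(CC)OS(=O)(=O)C(F)(F)F
Why: A silyl triflate with a hindered pyridine base silylates primary and tertiary hydroxyls alike (standard silyl ether formation), which stops relactonisation and installs the C7 protecting group that stays on until step 14.

**Step 3**
Reactants: 3 (3R)-N-methoxy-N,3-dimethyl-3,5-bis(triethylsilyloxy)pentanamide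
Product: 4 (3R)-N-methoxy-N,3-dimethyl-5-oxo-3-(triethylsilyloxy)pentanamide
Conditions: (COCl)2, DMSO, CH2Cl2, −78 to −40 °C; Et3N, −78 to 0 °C
Reagents that add atoms: none
Why: Under Swern conditions a primary triethylsilyl ether is attacked by the chlorosulfonium salt and oxidised directly to the aldehyde while hindered silyl ethers stay on (known selective oxidative desilylation), so the tertiary C7–OTES and the Weinreb amide survive and a separate deprotection is saved.

**Step 4**
Reactants: 4 (3R)-N-methoxy-N,3-dimethyl-5-oxo-3-(triethylsilyloxy)pentanamide; 5 methyl propiolate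
Product: 7 methyl (6R)-4-hydroxy-8-[methoxy(methyl)amino]-6-methyl-8-oxo-6-(triethylsilyloxy)oct-2-ynoate (both epimers at ring C5), via lithium acetylide 6 (not isolated)
Conditions: 5, LiN(SiMe3)2, THF, −78 °C; then 4, −78 °C; AcOH in THF at −78 °C
Reagents that add atoms: none
Why: 1,2-Addition of a lithium acetylide to an aldehyde at −78 °C is much faster than attack on the Weinreb amide, the cold acidic quench keeps the C5 alkoxide from closing a δ-lactone on C9, and no control at C5 is sought because this centre is erased in step 5.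

**Step 5**
Reactants: 7 methyl (6R)-4-hydroxy-8-[methoxy(methyl)amino]-6-methyl-8-oxo-6-(triethylsilyloxy)oct-2-ynoate
Product: 8 methyl (6R)-8-[methoxy(methyl)amino]-6-methyl-4,8-dioxo-6-(triethylsilyloxy)oct-2-ynoate
Conditions: Dess–Martin periodinane, CH2Cl2, 0 °C to rt; short silica plug
Reagents that add atoms: none
Why: Dess–Martin oxidation turns the propargylic alcohol into the ynone under nearly neutral, non-aqueous conditions that avoid β-elimination of the C7 silyloxy group and Michael addition to the doubly activated alkyne.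

**Step 6**
Reactants: 8 methyl (6R)-8-[methoxy(methyl)amino]-6-methyl-4,8-dioxo-6-(triethylsilyloxy)oct-2-ynoate
Product: 10 methyl (4S,6R)-4-hydroxy-8-[methoxy(methyl)amino]-6-methyl-8-oxo-6-(triethylsilyloxy)oct-2-ynoate, via 9-BBN borinate 9 (not isolated)
Conditions: (S)-Alpine-Borane [B-isopinocampheyl-9-BBN from (−)-α-pinene, neat, 2 equiv], rt; then 30% H2O2, pH 7 buffer, MeOH, 0 °C
Reagents that add atoms: none
Why: In the Midland reduction the pinanyl β-hydride is delivered through a boat-like six-membered transition state with the slim alkynyl arm next to the pinane methyl group, so the (S)-reagent should give the (S)-propargylic alcohol at C5 by reagent control (electron-poor ynones react fastest, ester and amide are inert) and the minor C5 epimer, a diastereomer, can be removed by chromatography.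

**Step 7**
Reactants: 10 methyl (4S,6R)-4-hydroxy-8-[methoxy(methyl)amino]-6-methyl-8-oxo-6-(triethylsilyloxy)oct-2-ynoate
Product: 11 methyl (4S,6R)-4-(tert-butyldimethylsilyloxy)-8-[methoxy(methyl)amino]-6-methyl-8-oxo-6-(triethylsilyloxy)oct-2-ynoate
Conditions: TBSOTf, 2,6-lutidine, CH2Cl2, −78 to 0 °C
Reagents that add atoms: tert-butyldimethylsilyl triflate, CC(C)(C)[Si](C)(C)OS(=O)(=O)C(F)(F)F
Why: Fast silylation with a weak, hindered base caps C5–OH before it can lactonise onto C9 and avoids the amine-promoted redox isomerisation known for γ-hydroxy ynoates.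

**Step 8**
Reactants: 11 methyl (4S,6R)-4-(tert-butyldimethylsilyloxy)-8-[methoxy(methyl)amino]-6-methyl-8-oxo-6-(triethylsilyloxy)oct-2-ynoate; 12 isopropylmagnesium chloride
Product: 14 methyl (2Z,4S,6R)-4-(tert-butyldimethylsilyloxy)-3-isopropyl-8-[methoxy(methyl)amino]-6-methyl-8-oxo-6-(triethylsilyloxy)oct-2-enoate, via magnesium diisopropylcuprate 13 (not isolated)
Conditions: i-PrMgCl (3 equiv), CuBr·SMe2 (1.5 equiv), THF, −78 to −40 °C; then 11, −78 °C; sat. aq. NH4Cl added at −78 °C
Reagents that add atoms: none
Why: Conjugate syn-carbocupration of an alkynoate puts isopropyl on C4 and copper on C3 on the same side, and protonation at −78 °C, before the alkenylcuprate can equilibrate through its allenolate, leaves H3 cis to isopropyl and hence C2 cis to C5 (3Z), while silyl ethers and the Weinreb amide are inert to cuprates and a silyloxy group is too poor a leaving group for SN2′ displacement.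

**Step 9**
Reactants: 14 methyl (2Z,4S,6R)-4-(tert-butyldimethylsilyloxy)-3-isopropyl-8-[methoxy(methyl)amino]-6-methyl-8-oxo-6-(triethylsilyloxy)oct-2-enoate
Product: 16 (3R,5S,6Z)-5-(tert-butyldimethylsilyloxy)-8-hydroxy-6-isopropyl-3-methyl-3-(triethylsilyloxy)oct-6-enal, via bis(diisobutylaluminium) adduct 15 (not isolated)
Conditions: i-Bu2AlH (5 equiv), CH2Cl2, −78 to −40 °C; aq. potassium sodium tartrate
Reagents that add atoms: none
Why: i-Bu2AlH reduces the enoate fully to the allylic alcohol while the Weinreb amide stops at the chelated aluminium hemiaminal of 15, which releases the C9 aldehyde only on work-up, so both chain ends reach the needed oxidation levels in one operation without touching the 3Z alkene.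

**Step 10**
Reactants: 16 (3R,5S,6Z)-5-(tert-butyldimethylsilyloxy)-8-hydroxy-6-isopropyl-3-methyl-3-(triethylsilyloxy)oct-6-enal; 17 1-(triphenylphosphoranylidene)propan-2-one
Product: 18 (3E,6S,8S,9Z)-8-(tert-butyldimethylsilyloxy)-11-hydroxy-9-isopropyl-6-methyl-6-(triethylsilyloxy)undeca-3,9-dien-2-one
Conditions: 17 (2.5 equiv), toluene, 70 °C
Reagents that add atoms: none
Why: Wittig olefination with a stabilised, weakly basic ylide adds C10, C1 and the C1 methyl group to the enolisable β-silyloxy aldehyde without elimination, the distant allylic alcohol is a spectator, and the geometry of the new alkene is of no consequence.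

**Step 11**
Reactants: 18 (3E,6S,8S,9Z)-8-(tert-butyldimethylsilyloxy)-11-hydroxy-9-isopropyl-6-methyl-6-(triethylsilyloxy)undeca-3,9-dien-2-one
Product: 19 (6S,8S,9Z)-8-(tert-butyldimethylsilyloxy)-11-hydroxy-9-isopropyl-6-methyl-6-(triethylsilyloxy)undec-9-en-2-one
Conditions: [(Ph3P)CuH]6 (Stryker reagent, 0.4 equiv), H2O, degassed toluene, rt
Reagents that add atoms: none
Why: The copper hydride reduces only the conjugated C9=C10 bond by 1,4-hydride delivery and protonation of the copper enolate, so the isolated trisubstituted 3Z alkene, which hydrogenation over Pd/C would endanger, and both silyl ethers are left alone.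

**Step 12**
Reactants: 19 (6S,8S,9Z)-8-(tert-butyldimethylsilyloxy)-11-hydroxy-9-isopropyl-6-methyl-6-(triethylsilyloxy)undec-9-en-2-one
Product: 20 (2Z,4S,6S)-4-(tert-butyldimethylsilyloxy)-3-isopropyl-6-methyl-10-oxo-6-(triethylsilyloxy)undec-2-enal
Conditions: TEMPO (cat.), PhI(OAc)2, CH2Cl2, rt
Reagents that add atoms: none
Why: The oxoammonium (TEMPO) oxidation is selective for primary alcohols and is known to convert Z-allylic alcohols into Z-enals without isomerisation or over-oxidation, and with C5–O silylated no lactol or furan can form from the cis-disposed C2 and C5.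

**Step 13**
Reactants: 20 (2Z,4S,6S)-4-(tert-butyldimethylsilyloxy)-3-isopropyl-6-methyl-10-oxo-6-(triethylsilyloxy)undec-2-enal
Product: 22 (1E,3Z,5S,7S)-5-(tert-butyldimethylsilyloxy)-4-isopropyl-1,7-dimethyl-7-(triethylsilyloxy)cyclodeca-1,3-diene, via titanium pinacolate 21 (not isolated)
Conditions: TiCl3(DME)1.5 (12 equiv), Zn–Cu couple (40 equiv), DME, reflux 4 h; then 20 in DME by syringe pump over 30 h (final ca. 0.003 M), reflux 6 h more; cool, aq. K2CO3, pentane, Celite; AgNO3-impregnated silica
Reagents that add atoms: none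
Why: Zerovalent titanium made from TiCl3(DME)1.5 and Zn–Cu passes one electron to each carbonyl group of 20, the two titanium-bound ketyls (the C2 ketyl is delocalised over C2–C4) join C1 to C2 to give pinacolate 21, and at reflux both C–O bonds are broken on the metal to leave the C1=C2 alkene. The closest known reaction type is the intramolecular McMurry keto–aldehyde coupling, which closes ten-membered and larger carbocycles and tolerates enals and silyl ethers. The ten-membered ring closes end to end between the termini of the 1,10-dicarbonyl chain (exo with respect to both C=O bonds), with both oxygens held on one titanium template and slow addition keeping 20 dilute enough to suppress dimerisation. No stereocentre is formed; C5 and C7 are spectators, and C5–O is carried as a silyl ether, a poor leaving group next to the delocalised ketyl, which is why the aroyl ester is put on only afterwards. The step needs E geometry at C1=C2 and retention of 3Z: 3Z is brought in from 20 and is backed by the fully substituted C4, whereas E arises only when 21 is deoxygenated and is favoured merely by the lower strain of the arrangement with C10 and C3 anti across the new bond. The alkene geometry is therefore the first thing to check (NOE between H2 and the C10 methylene), and any Z isomer is removed on the silver-loaded silica.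

**Step 14**
Reactants: 22 (1E,3Z,5S,7S)-5-(tert-butyldimethylsilyloxy)-4-isopropyl-1,7-dimethyl-7-(triethylsilyloxy)cyclodeca-1,3-diene
Product: 23 (1E,3Z,5S,7S)-4-isopropyl-1,7-dimethylcyclodeca-1,3-diene-5,7-diol
Conditions: Bu4NF (5 equiv), THF, rt to 40 °C
Reagents that add atoms: none
Why: Fluoride cleaves both Si–O bonds (fluoride desilylation) under basic, non-ionising conditions that spare the acid-sensitive dienyl carbinol and leave both C–O stereocentres untouched.

**Step 15**
Reactants: 24 4-hydroxybenzoic acid
Product: 26 4-(tert-butyldimethylsilyloxy)benzoic acid, via silyl ester 25 (not isolated)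
Conditions: TBSCl (2.3 equiv), imidazole, DMF, rt; then AcOH–THF–H2O (3:1:1), rt
Reagents that add atoms: tert-butyldimethylsilyl chloride, CC(C)(C)[Si](C)(C)Cl
Why: Exhaustive silylation followed by mild aqueous acid exploits the far greater lability of a silyl ester compared with an aryl silyl ether, so only the carboxyl group is set free.

**Step 16**
Reactants: 23 (1E,3Z,5S,7S)-4-isopropyl-1,7-dimethylcyclodeca-1,3-diene-5,7-diol; 26 4-(tert-butyldimethylsilyloxy)benzoic acid
Product: 28 (1E,3Z,5S,7S)-7-hydroxy-4-isopropyl-1,7-dimethylcyclodeca-1,3-dien-5-yl 4-(tert-butyldimethylsilyloxy)benzoate, via acid chloride 27 (not isolated)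
Conditions: 26 (1.2 equiv), 1-chloro-N,N,2-trimethylprop-1-en-1-amine (Ghosez reagent), CH2Cl2, 0 °C; then 23, pyridine, DMAP (cat.), 0 °C to rt
Reagents that add atoms: none
Why: Neutral acid chloride formation keeps the aryl silyl ether intact, DMAP-catalysed acylation distinguishes the secondary C5–OH from the tertiary C7–OH on steric grounds, and the C5–O bond is not broken, so 5S is retained.

**Step 17**
Reactants: 28 (1E,3Z,5S,7S)-7-hydroxy-4-isopropyl-1,7-dimethylcyclodeca-1,3-dien-5-yl 4-(tert-butyldimethylsilyloxy)benzoate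
Product: 29 (1E,3Z,5S,7S)-7-hydroxy-4-isopropyl-1,7-dimethylcyclodeca-1,3-dien-5-yl 4-hydroxybenzoate (CNP0130127.1)
Conditions: Bu4NF (1.1 equiv), AcOH (1.1 equiv), THF, 0 °C
Reagents that add atoms: none
Why: Aryl silyl ethers are the most fluoride-labile silyl ethers, so buffered fluoride at 0 °C should free the phenol quickly without cleaving or migrating the C5 ester.

**Compound list**
1 | (R)-mevalonolactone, (4R)-4-hydroxy-4-methyloxan-2-one | C[C@@]1(O)CCOC(=O)C1 | starting material
2 | (3R)-3,5-dihydroxy-N-methoxy-N,3-dimethylpentanamide | OCC[C@@](C)(O)CC(=O)N(C)OC | intermediate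
3 | (3R)-N-methoxy-N,3-dimethyl-3,5-bis(triethylsilyloxy)pentanamide | CC[Si](CC)(CC)OCC[C@@](C)(O[Si](CC)(CC)CC)CC(=O)N(C)OC | intermediate
4 | (3R)-N-methoxy-N,3-dimethyl-5-oxo-3-(triethylsilyloxy)pentanamide | O=CC[C@@](C)(O[Si](CC)(CC)CC)CC(=O)N(C)OC | intermediate
5 | methyl propiolate | C#CC(=O)OC | starting material
6 | lithium methyl propiolate (not isolated) | [Li]C#CC(=O)OC | intermediate
7 | methyl (6R)-4-hydroxy-8-[methoxy(methyl)amino]-6-methyl-8-oxo-6-(triethylsilyloxy)oct-2-ynoate, both epimers at ring C5 | COC(=O)C#CC(O)C[C@@](C)(O[Si](CC)(CC)CC)CC(=O)N(C)OC | intermediate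
8 | methyl (6R)-8-[methoxy(methyl)amino]-6-methyl-4,8-dioxo-6-(triethylsilyloxy)oct-2-ynoate | COC(=O)C#CC(=O)C[C@@](C)(O[Si](CC)(CC)CC)CC(=O)N(C)OC | intermediate
9 | 9-BBN borinate of 10 (not isolated) | COC(=O)C#C[C@@H](OB1C2CCCC1CCC2)C[C@@](C)(O[Si](CC)(CC)CC)CC(=O)N(C)OC | intermediate
10 | methyl (4S,6R)-4-hydroxy-8-[methoxy(methyl)amino]-6-methyl-8-oxo-6-(triethylsilyloxy)oct-2-ynoate | COC(=O)C#C[C@@H](O)C[C@@](C)(O[Si](CC)(CC)CC)CC(=O)N(C)OC | intermediate
11 | methyl (4S,6R)-4-(tert-butyldimethylsilyloxy)-8-[methoxy(methyl)amino]-6-methyl-8-oxo-6-(triethylsilyloxy)oct-2-ynoate | COC(=O)C#C[C@@H](O[Si](C)(C)C(C)(C)C)C[C@@](C)(O[Si](CC)(CC)CC)CC(=O)N(C)OC | intermediate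
12 | isopropylmagnesium chloride | CC(C)[Mg]Cl | starting material
13 | chloromagnesium diisopropylcuprate (not isolated) | CC(C)[Cu-]C(C)C.[Mg+]Cl | intermediate
14 | methyl (2Z,4S,6R)-4-(tert-butyldimethylsilyloxy)-3-isopropyl-8-[methoxy(methyl)amino]-6-methyl-8-oxo-6-(triethylsilyloxy)oct-2-enoate | COC(=O)\C=C(\C(C)C)[C@@H](O[Si](C)(C)C(C)(C)C)C[C@@](C)(O[Si](CC)(CC)CC)CC(=O)N(C)OC | intermediate
15 | C2 diisobutylaluminium alkoxide / C9 O-diisobutylaluminium N-methoxy-N-methyl hemiaminal (not isolated) | CC(C)C[Al](CC(C)C)OC\C=C(\C(C)C)[C@@H](O[Si](C)(C)C(C)(C)C)C[C@@](C)(O[Si](CC)(CC)CC)CC(O[Al](CC(C)C)CC(C)C)N(C)OC | intermediate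
16 | (3R,5S,6Z)-5-(tert-butyldimethylsilyloxy)-8-hydroxy-6-isopropyl-3-methyl-3-(triethylsilyloxy)oct-6-enal | OC\C=C(\C(C)C)[C@@H](O[Si](C)(C)C(C)(C)C)C[C@@](C)(O[Si](CC)(CC)CC)CC=O | intermediate
17 | 1-(triphenylphosphoranylidene)propan-2-one | CC(=O)C=P(c1ccccc1)(c1ccccc1)c1ccccc1 | starting material
18 | (3E,6S,8S,9Z)-8-(tert-butyldimethylsilyloxy)-11-hydroxy-9-isopropyl-6-methyl-6-(triethylsilyloxy)undeca-3,9-dien-2-one | OC\C=C(\C(C)C)[C@@H](O[Si](C)(C)C(C)(C)C)C[C@@](C)(O[Si](CC)(CC)CC)C/C=C/C(C)=O | intermediate
19 | (6S,8S,9Z)-8-(tert-butyldimethylsilyloxy)-11-hydroxy-9-isopropyl-6-methyl-6-(triethylsilyloxy)undec-9-en-2-one | OC\C=C(\C(C)C)[C@@H](O[Si](C)(C)C(C)(C)C)C[C@@](C)(O[Si](CC)(CC)CC)CCCC(C)=O | intermediate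
20 | (2Z,4S,6S)-4-(tert-butyldimethylsilyloxy)-3-isopropyl-6-methyl-10-oxo-6-(triethylsilyloxy)undec-2-enal (ring-closure precursor) | O=C\C=C(\C(C)C)[C@@H](O[Si](C)(C)C(C)(C)C)C[C@@](C)(O[Si](CC)(CC)CC)CCCC(C)=O | intermediate
21 | cyclic titanium C1,C2-pinacolate of the ten-membered ring, C1/C2 configuration not fixed (not isolated) | CC12O[Ti]OC1\C=C(\C(C)C)[C@@H](O[Si](C)(C)C(C)(C)C)C[C@@](C)(O[Si](CC)(CC)CC)CCC2 | intermediate
22 | (1E,3Z,5S,7S)-5-(tert-butyldimethylsilyloxy)-4-isopropyl-1,7-dimethyl-7-(triethylsilyloxy)cyclodeca-1,3-diene | C/C1=C\C=C(\C(C)C)[C@@H](O[Si](C)(C)C(C)(C)C)C[C@@](C)(O[Si](CC)(CC)CC)CCC1 | intermediate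
23 | (1E,3Z,5S,7S)-4-isopropyl-1,7-dimethylcyclodeca-1,3-diene-5,7-diol | C/C1=C\C=C(\C(C)C)[C@@H](O)C[C@@](C)(O)CCC1 | intermediate
24 | 4-hydroxybenzoic acid | OC(=O)c1ccc(O)cc1 | starting material
25 | tert-butyldimethylsilyl 4-(tert-butyldimethylsilyloxy)benzoate (not isolated) | CC(C)(C)[Si](C)(C)OC(=O)c1ccc(O[Si](C)(C)C(C)(C)C)cc1 | intermediate
26 | 4-(tert-butyldimethylsilyloxy)benzoic acid | OC(=O)c1ccc(O[Si](C)(C)C(C)(C)C)cc1 | intermediate
27 | 4-(tert-butyldimethylsilyloxy)benzoyl chloride (not isolated) | ClC(=O)c1ccc(O[Si](C)(C)C(C)(C)C)cc1 | intermediate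
28 | (1E,3Z,5S,7S)-7-hydroxy-4-isopropyl-1,7-dimethylcyclodeca-1,3-dien-5-yl 4-(tert-butyldimethylsilyloxy)benzoate | C/C1=C\C=C(\C(C)C)[C@@H](OC(=O)c2ccc(O[Si](C)(C)C(C)(C)C)cc2)C[C@@](C)(O)CCC1 | intermediate
29 | (1E,3Z,5S,7S)-7-hydroxy-4-isopropyl-1,7-dimethylcyclodeca-1,3-dien-5-yl 4-hydroxybenzoate | C/C1=C\C=C(\C(C)C)[C@@H](OC(=O)c2ccc(O)cc2)C[C@@](C)(O)CCC1 | target

**Total step count:** 17
**Longest linear sequence:** 16 steps (1–14, 16, 17)

**Steps most likely to fail**

Step 13 (McMurry ring closure).
- What may go wrong: deoxygenation on the metal surface is not stereospecific, so E control at C1=C2 may be lost. The delocalised ketyl may expel the C5 silyloxy group, the Lewis-acidic titanium chlorides may strip the C7 silyl ether, and intermolecular coupling may compete.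
- Fallback, from 20 back to 22: C–C bond formation and deoxygenation are separated, so that the geometry follows from a stereospecific elimination. The same titanium reagent is used at 25 °C, where the reaction stops at pinacolate 21.
- Aqueous K2CO3 work-up and chromatography should give the like-configured (1R,2R)-diol F1 and (1S,2S)-diol F2, separated from their diastereomers.
- Thiocarbonyldiimidazole with DMAP in warm toluene converts them into the (1R,2R)-thionocarbonate F3 and the (1S,2S)-thionocarbonate F4.
- A Corey–Winter elimination in its mild form (1,3-dimethyl-2-phenyl-1,3,2-diazaphospholidine, 40 °C) extrudes CO2 in a syn manner. C10 and C3 are trans on the five-membered ring of F3 and F4, so only the E alkene of 22 can result.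

Step 8 (carbocupration).
- What may go wrong: the alkenylcuprate may leak geometry through its allenolate before protonation, and transfer of the secondary alkyl group to the congested C4 may be sluggish.
- Fallback, from 11 back to 14: the C4–isopropyl bond is made by cross-coupling on a geometrically defined, purifiable alkenyl halide.
- Bu3SnCu(SPh)Li in THF–MeOH at −78 °C adds tin and hydrogen syn, with the proton source present from the start so that the kinetic adduct is trapped at once. This gives the (2E)-3-tributylstannyl enoate F5.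
- Iododestannylation (I2, CH2Cl2, 0 °C) with retention gives the (2E)-3-iodo enoate F6.
- A Negishi coupling with i-PrZnBr, Pd(OAc)2 and CPhos at rt replaces iodine by isopropyl with retention to give 14.

Step 6 (Midland reduction).
- What may go wrong: hydride transfer to the neopentyl-type ynone may be slow. The reagent may then dissociate to 9-BBN, which erodes facial selectivity, and the C7 silyloxy group may β-eliminate from the activated ketone.
- Fallback, from 4 back to 10: the ynone is bypassed by a catalytic asymmetric alkynylation. Methyl propiolate 5 is zincated with Me2Zn to the methylzinc acetylide F7, which adds to aldehyde 4 in toluene at 0 °C under a dinuclear zinc–ProPhenol catalyst.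
- This gives 10 directly, so steps 4–6 shrink to one operation.
- The ligand antipode that leads to 5S is fixed on the first run by Mosher ester analysis.

**Further compounds**
F1 | step 13 | (1R,2R,3Z,5S,7S)-5-(tert-butyldimethylsilyloxy)-4-isopropyl-1,7-dimethyl-7-(triethylsilyloxy)cyclodec-3-ene-1,2-diol | C[C@]1(O)[C@H](O)\C=C(\C(C)C)[C@@H](O[Si](C)(C)C(C)(C)C)C[C@@](C)(O[Si](CC)(CC)CC)CCC1
F2 | step 13 | (1S,2S,3Z,5S,7S)-5-(tert-butyldimethylsilyloxy)-4-isopropyl-1,7-dimethyl-7-(triethylsilyloxy)cyclodec-3-ene-1,2-diol | C[C@@]1(O)[C@@H](O)\C=C(\C(C)C)[C@@H](O[Si](C)(C)C(C)(C)C)C[C@@](C)(O[Si](CC)(CC)CC)CCC1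
F3 | step 13 | cyclic 1,2-thionocarbonate of the (1R,2R)-diol | C[C@]12OC(=S)O[C@@H]1\C=C(\C(C)C)[C@@H](O[Si](C)(C)C(C)(C)C)C[C@@](C)(O[Si](CC)(CC)CC)CCC2
F4 | step 13 | cyclic 1,2-thionocarbonate of the (1S,2S)-diol | C[C@@]12OC(=S)O[C@H]1\C=C(\C(C)C)[C@@H](O[Si](C)(C)C(C)(C)C)C[C@@](C)(O[Si](CC)(CC)CC)CCC2
F5 | step 8 | methyl (2E,4S,6R)-4-(tert-butyldimethylsilyloxy)-8-[methoxy(methyl)amino]-6-methyl-8-oxo-3-(tributylstannyl)-6-(triethylsilyloxy)oct-2-enoate | COC(=O)\C=C(\[Sn](CCCC)(CCCC)CCCC)[C@@H](O[Si](C)(C)C(C)(C)C)C[C@@](C)(O[Si](CC)(CC)CC)CC(=O)N(C)OC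
F6 | step 8 | methyl (2E,4S,6R)-4-(tert-butyldimethylsilyloxy)-3-iodo-8-[methoxy(methyl)amino]-6-methyl-8-oxo-6-(triethylsilyloxy)oct-2-enoate | COC(=O)\C=C(\I)[C@@H](O[Si](C)(C)C(C)(C)C)C[C@@](C)(O[Si](CC)(CC)CC)CC(=O)N(C)OC
F7 | step 6 | methyl 3-(methylzincio)propiolate | C[Zn]C#CC(=O)OC
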